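# Proposal: synthesis of CNP0271189.1 (32) by late Ni/Cr closure of the C3–C4 bond

Locants follow germacrane numbering (C1–C10 ring, lactone C11(=C13)–C12(=O)–O–C6, C14 on C10, C15 on C4).

## The problem

Compound 32 is a germacranolide: a ten-membered carbocycle (C1–C10) fused across C6–C7 to an α-methylene-γ-butyrolactone (oxygen on C6, C12 carbonyl, exocyclic C11=C13). Read from the SMILES, the fusion is cis, so the ring arms C5 and C8 leave the lactone on the same face. There are five stereocentres in two sets. The first is the contiguous triad C6 (S), C7 (R), C8 (R), in which both C–O bonds lie anti to the C7–C11 branch of the extended chain. The second is the syn 1,2-diol C10 (S, tertiary, methyl-bearing) and C1 (S). The C9 methylene on one flank, and the C3 ketone with the C4=C5 alkene on the other, insulate the two sets, so each needs its own source of chirality. C10 cannot steer an addition at C1 reliably, because its two carbon arms differ only as CH3 against CH2R. The fragile groups are: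

- the exocyclic enoate (Michael acceptor);
- the angelate at O8 (drifts to the tiglate under nucleophilic catalysis or heat);
- the C1/C3 β-hydroxy ketone (retro-aldol, dehydration);
- the O10/C3 γ-hydroxy carbonyl pair (lactol or hemiketal formation);
- a Z trisubstituted enone in a strained medium ring.

The feature that opens the key step is that the ketone carbon C3 is bonded to C4, the methyl-bearing sp2 carbon of the only ring alkene, whose other end C5 hangs on the lactone carbinol C6. A (Z)-2-iodoalkene at C4 and an aldehyde at C3 can therefore be joined with the alkene geometry fixed beforehand and with the C3 configuration of no consequence.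

## Retrosynthesis

**32 ⇐ 31 ⇐ 30 (no skeletal bond cut).** The two silyl ethers of 31 are removed last under buffered fluoride, so the β-hydroxy ketone and the free O10 appear only in the final step. The enone 31 comes from the allylic alcohol 30 by oxidation. This lets the ring be closed by a carbonyl addition whose new stereocentre is afterwards erased; the forward steps only have to spare the enoates and silyl ethers.

**30 ⇐ 28 (cut C3–C4).** The ring is opened between the carbinol carbon and the alkene carbon, giving the alkenyl iodide–aldehyde 28. The neighbouring cuts are weaker: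

- C2–C3 (aldol) would have to create C1 inside the ring;
- C4=C5 (olefination) would leave the Z geometry to the ring;
- C7–C8 (allylation) would set two of the triad centres during ring closure.

The C3–C4 cut leaves every stereocentre and the alkene geometry to be made on open chains. The forward step must add an alkenyl metal to an aldehyde in the presence of a lactone, two enoates and an angelate, and must favour ring closure over oligomerisation.

**28 ⇐ 26 ⇐ 25 (functional handles).** The C3 aldehyde is stored as the terminal alkene of an allyl group (C2, C3 and one sacrificial carbon) and released by oxidative cleavage of 26. O10 is silylated (25 → 26) just before, because a free O10 would trap the C3 aldehyde as a five-membered lactol. The cleavage must pick the only electron-rich alkene out of four.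

**25 ⇐ 20 + 21 (cut C4=C5).** The iodoalkene is made from the C5 aldehyde 20 and the two-carbon phosphonium salt 21 by an α-iodoethylidene Wittig reaction. This puts C6 and iodine cis, which is exactly the geometry the ring needs, and it brings in C4 and C15 from a bulk chemical. The forward reaction has to leave the stereocentre next to the aldehyde untouched.

**20 ⇐ 19 ⇐ 17 ⇐ 14 + 15 (lactone C12–O6 and ester C–O8).** The C5 aldehyde is the oxidised primary alcohol of 19. The lactone of 19 arises when the acetonide of 17 is removed and O6 closes on the C12 methyl ester. The angelate (from angelic acid 15) is put on O8 in the open hydroxy ester 14 first, so that only O6 can form a five-membered lactone; this avoids any choice between a 6,12- and an 8,12-olide. One acid treatment is asked to unmask, desilylate O10 and lactonise while a hindered secondary silyl ether survives.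

**14 ⇐ 8 + 12 (cut C7–C8).** This is the convergent step. The aldehyde 8 carries the diol half and the allylic bromide 12 carries C5–C7 and C11–C13. A Barbier-type 2-(alkoxycarbonyl)allylation forms C7–C8, creates C7 and C8, and installs the complete methylene-lactone carbon set. Cutting C6–C7 instead would require a far more elaborate bromide made from a C7 aldehyde of the large fragment. With the chosen cut the stereogenic partner is small, comes from the chiral pool, and is made in two steps. The forward reaction must give the syn adduct and must use the C6 stereocentre to choose the face of C7.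

**12 ⇐ 11 ⇐ 9 + 10 (cut C7–C11).** The bromide is the allylically transposed Morita–Baylis–Hillman adduct of (S)-glyceraldehyde acetonide 9 and methyl acrylate 10. Compound 9 supplies C5, C6 (with the correct configuration), C7 and both oxygens; 10 supplies C11–C13. The carbinol stereocentre of 11 is lost in the transposition, so only the alkene geometry matters.

**8 ⇐ 7 ⇐ 6 ⇐ 5 (cut C1–C2).** C1 is created by a reagent-controlled allylboration of the α-quaternary aldehyde 5, since C10 cannot control it. The allyl group serves as the masked C2–C3 aldehyde. The C8 ester of 5 needs no protection and is reduced to the aldehyde 8 only when required.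

**5 ⇐ 4 ⇐ 3 ⇐ 2 ⇐ 1 (chiral pool).** (S)-Citramalic acid 1 contains C1, C10 with its methyl and oxygen in the correct configuration, C9 and C8. The two carboxyls are told apart by hydroxyl-directed reduction of the ester next to the tertiary alcohol (2 → 3). Bis-silylation and direct oxidation of the primary silyl ether give 5.

## Roads not taken

**Alternative 1:** The ring would be opened at C2–C3 and C1–O, treating the C1/C3 β-hydroxy ketone as an isoxazoline. In the forward sense the C3 aldoxime A1 is converted in the flask into its 1,3-dipole, which adds across the terminal C1=C2 alkene under high dilution. This gives the isoxazoline-bridged cyclodecene A2, closing the carbocycle, forming C2–C3 and placing oxygen on C1 in one operation.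

- Merits: the aldol unit stays masked and cannot fragment or dehydrate; no metal is needed; the Z alkene is carried in as in the chosen plan; C1 is set without a chiral reagent.
- Weak points: bridged intramolecular dipolar cycloadditions are least favourable in the ten-membered range, where dimerisation of the dipole competes. The face of the alkene is chosen only by the adjacent quaternary C10. A2 still has C11 as CH2 and a silyl ether on O8, so after ring closure the route needs N–O cleavage, imine hydrolysis, α-methylenation of a lactone next to a more acidic ketone, and the silyl-to-angelate exchange.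
- Comparison: this road is better for C1 and for the safety of the β-hydroxy ketone. The chosen plan spends a stoichiometric chiral borane on C1 and moves a silyl group on and off O10. In return the methylene lactone and the angelate are in place before the ring closes, and only two steps follow it.

**Alternative 2:** The ten-membered ring would be made by enlarging a six-membered one. The alkoxide of the trans-1,2-dialkenylcyclohexenol A3 undergoes an anionic oxy-Cope shift that forms C8–C9 and breaks C1–C6, and kinetic protonation gives the (4Z,1(10)E)-dienone A4.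

- Merits: no cyclisation entropy and no high dilution; the precursor comes from an inexpensive terpene-derived ring; chirality is transferred through a chair to C8.
- Weak points: A4 has its ketone at C6 and a silyl ether at C3, so the oxidation pattern must be transposed. C7 must be alkylated with the three-carbon lactone unit, C6 reduced cis to it, and the 1(10) alkene dihydroxylated to the C1/C10 diol. All of this takes place on a flexible macrocycle whose conformation alone decides four stereocentres.
- Comparison: this road is better for the ring-forming event itself. The chosen plan accepts a harder ring closure so that all five stereocentres are set on open chains by the chiral pool, a chiral reagent and a chair transition state.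

Key step: step 17

Remark on the chemistry: the descriptors of 32 are read from the SMILES as 1S,6S,7R,8R,10S. Aldehyde 9 and (−)-B-allyldiisopinocampheylborane are taken as purchasable and used fresh.

## Route

Step 1
Reactants: 1 (S)-citramalic acid
Product: 2 dimethyl (S)-citramalate
Conditions: MeOH, H2SO4 (cat.), reflux
Reagents that add atoms: methanol, CO
Why: Fischer esterification of both carboxyls; the tertiary alcohol and the quaternary stereocentre are not involved.

Step 2
Reactants: 2 dimethyl (S)-citramalate
Product: 3 methyl (S)-3,4-dihydroxy-3-methylbutanoate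
Conditions: BH3·SMe2, NaBH4 (5 mol%), THF, 0 °C to rt; MeOH
Reagents that add atoms: none
Why: Hydroxyl-directed borane reduction: the alkoxyborane formed at the tertiary OH delivers hydride through a five-membered ring to the adjacent ester only, so the C1 ester is reduced and the C8 ester is kept.

Step 3
Reactants: 3 methyl (S)-3,4-dihydroxy-3-methylbutanoate
Product: 4 methyl (S)-3-methyl-3,4-bis(triethylsilyloxy)butanoate
Conditions: TESOTf, 2,6-lutidine, CH2Cl2, −78 to 0 °C
Reagents that add atoms: triethylsilyl trifluoromethanesulfonate, CC[Si](CC)(CC)OS(=O)(=O)C(F)(F)F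
Why: Silyl triflate silylation of the primary and the tertiary hydroxyl in one operation; it prevents γ-lactonisation of the diol ester.

Step 4
Reactants: 4 methyl (S)-3-methyl-3,4-bis(triethylsilyloxy)butanoate
Product: 5 methyl (S)-3-methyl-4-oxo-3-(triethylsilyloxy)butanoate
Conditions: (COCl)2, DMSO, CH2Cl2, −78 to −40 °C; Et3N, to 0 °C
Reagents that add atoms: none
Why: Swern oxidation applied directly to a primary triethylsilyl ether, which is cleaved and oxidised by the chlorosulfonium salt while the tertiary silyl ether stays; the aldehyde has no α-hydrogen and cannot epimerise.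

Step 5
Reactants: 5 methyl (S)-3-methyl-4-oxo-3-(triethylsilyloxy)butanoate
Product: 6 methyl (3S,4S)-4-hydroxy-3-methyl-3-(triethylsilyloxy)hept-6-enoate
Conditions: (−)-Ipc2B(allyl), Et2O, −78 °C; NaBO3·4H2O, THF/H2O, rt
Reagents that add atoms: (−)-B-allyldiisopinocampheylborane, C=CCB([C@@H]1C[C@@H]2C[C@H]([C@H]1C)C2(C)C)[C@@H]1C[C@@H]2C[C@H]([C@H]1C)C2(C)C
Why: Brown allylboration through a closed chair; the reagent from (+)-α-pinene (the one that gives (S)-1-phenylbut-3-en-1-ol from benzaldehyde) sets C1 as S by reagent control, which is needed because the quaternary C10 discriminates poorly. The ester is inert at −78 °C, and the mild non-basic work-up and prompt use avoid δ-lactonisation.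

Step 6
Reactants: 6 methyl (3S,4S)-4-hydroxy-3-methyl-3-(triethylsilyloxy)hept-6-enoate
Product: 7 methyl (3S,4S)-4-(tert-butyldimethylsilyloxy)-3-methyl-3-(triethylsilyloxy)hept-6-enoate
Conditions: TBSOTf, 2,6-lutidine, CH2Cl2, −78 to 0 °C
Reagents that add atoms: tert-butyldimethylsilyl trifluoromethanesulfonate, CC(C)(C)[Si](C)(C)OS(=O)(=O)C(F)(F)F
Why: Silyl triflate silylation of the hindered secondary C1 hydroxyl; it removes the nucleophile that could close a δ-lactone on the C8 ester.

Step 7
Reactants: 7 methyl (3S,4S)-4-(tert-butyldimethylsilyloxy)-3-methyl-3-(triethylsilyloxy)hept-6-enoate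
Product: 8 (3S,4S)-4-(tert-butyldimethylsilyloxy)-3-methyl-3-(triethylsilyloxy)hept-6-enal
Conditions: i-Bu2AlH, CH2Cl2, −78 °C; aq. KNaC4H4O6 (potassium sodium tartrate)
Reagents that add atoms: none
Why: Partial reduction of the methyl ester with i-Bu2AlH; the tetrahedral aluminium acetal is stable at −78 °C and releases the C8 aldehyde on work-up.

Step 8
Reactants: 9 (S)-2,2-dimethyl-1,3-dioxolane-4-carbaldehyde; 10 methyl acrylate
Product: 11 methyl 2-{[(4S)-2,2-dimethyl-1,3-dioxolan-4-yl](hydroxy)methyl}prop-2-enoate (both carbinol epimers)
Conditions: DABCO, neat, rt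
Reagents that add atoms: none
Why: Morita–Baylis–Hillman reaction forms C7–C11; the carbinol configuration does not matter because that centre becomes sp2 in step 9.

Step 9
Reactants: 11 methyl 2-{[(4S)-2,2-dimethyl-1,3-dioxolan-4-yl](hydroxy)methyl}prop-2-enoate
Product: 12 methyl (Z)-2-(bromomethyl)-3-[(4R)-2,2-dimethyl-1,3-dioxolan-4-yl]prop-2-enoate
Conditions: NBS, Me2S, CH2Cl2, 0 °C to rt
Reagents that add atoms: N-bromosuccinimide, O=C1CCC(=O)N1Br
Why: Corey–Kim-type activation of the allylic alcohol and SN2′ attack of bromide give the conjugated bromide with C6 cis to CH2Br (the stable geometry, β-hydrogen syn to the ester); the conditions are acid-free and keep the acetonide.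

Step 10
Reactants: 8 (3S,4S)-4-(tert-butyldimethylsilyloxy)-3-methyl-3-(triethylsilyloxy)hept-6-enal; 12 methyl (Z)-2-(bromomethyl)-3-[(4R)-2,2-dimethyl-1,3-dioxolan-4-yl]prop-2-enoate
Product: 14 methyl (3R,4R,6S,7S)-7-(tert-butyldimethylsilyloxy)-3-[(4R)-2,2-dimethyl-1,3-dioxolan-4-yl]-4-hydroxy-6-methyl-2-methylidene-6-(triethylsilyloxy)dec-9-enoate, via allylindium dibromide 13 (not isolated)
Conditions: indium powder, THF/H2O (1:1), rt
Reagents that add atoms: none
Why: Indium-mediated Barbier 2-(alkoxycarbonyl)allylation through a Zimmerman–Traxler chair in which the C6 substituent, cis to the metal-bearing carbon, is axial and the aldehyde residue equatorial, which gives the syn C7/C8 pair. A(1,3) strain holds H6 in the alkene plane, and the aldehyde should be delivered by indium to the C7 face that bears the dioxolane oxygen (which can coordinate the metal) and is anti to C5, giving the required C6/C7 relation. Vinyl-free neutral aqueous conditions spare both silyl ethers and the acetonide.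

Step 11
Reactants: 14 Barbier adduct (free C8 hydroxyl); 15 angelic acid
Product: 17 methyl (3R,4R,6S,7S)-4-(angeloyloxy)-7-(tert-butyldimethylsilyloxy)-3-[(4R)-2,2-dimethyl-1,3-dioxolan-4-yl]-6-methyl-2-methylidene-6-(triethylsilyloxy)dec-9-enoate, via angelic 2,4,6-trichlorobenzoic anhydride 16 (not isolated)
Conditions: 15, 2,4,6-trichlorobenzoyl chloride, Et3N, toluene, rt; then 14, 75 °C
Reagents that add atoms: none
Why: Yamaguchi esterification with the preformed mixed anhydride and no nucleophilic catalyst, the protocol that keeps the Z geometry of angelates; acylation of O8 before any lactone exists fixes which oxygen carries the ester.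

Step 12
Reactants: 17 C8 angelate with acetonide and tertiary silyl ether
Product: 19 (1S,6R,7R,8R,10S) lactone diol: 6,12-olide with C11=C13 bearing C5H2OH on C6 and on C7 the chain C8H(OAng)–C9H2–C10(CH3)(OH)–C1H(OTBS)–C2H2–C3H=CH2, via triol methyl ester 18 (not isolated)
Conditions: CSA (0.2 equiv), MeOH, 0 °C to rt; evaporate; CSA, CH2Cl2, rt
Reagents that add atoms: none
Why: Acid-catalysed transketalisation removes the acetonide and the tertiary triethylsilyl ether, and O6 then closes the five-membered lactone on the C12 methyl ester (favoured over the six-membered lactone through O5). The neopentyl-like secondary TBS ether at C1 should survive, and the cis lactone follows from C6 and C7 as already set.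

Step 13
Reactants: 19 lactone diol
Product: 20 (1S,6R,7R,8R,10S) C5 aldehyde of the lactone (C10 hydroxyl free)
Conditions: Dess–Martin periodinane, NaHCO3, CH2Cl2, 0 °C to rt
Reagents that add atoms: none
Why: Dess–Martin oxidation of the primary alcohol; the tertiary C10 hydroxyl cannot be oxidised, and the buffered neutral medium guards C6 against epimerisation.

Step 14
Reactants: 20 C5 aldehyde; 21 ethyltriphenylphosphonium iodide
Product: 25 (1S,6R,7R,8R,10S) lactone bearing the (Z)-2-iodoprop-1-enyl group on C6 (C10 hydroxyl free), via ethylidenetriphenylphosphorane 22 (not isolated), via (1-iodoethyl)triphenylphosphonium iodide 23 (not isolated), via (1-iodoethylidene)triphenylphosphorane 24 (not isolated)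
Conditions: 21, n-BuLi, THF, rt; I2, −78 °C; NaN(SiMe3)2, −78 to −20 °C; then 20, −78 °C
Reagents that add atoms: iodine, II
Why: Stork–Zhao olefination: the unstabilised α-iodo ylide adds to the aldehyde under kinetic control and collapses to the alkene with C6 and iodine cis (Z). At −78 °C the aldehyde should react faster than the enoates, and the weakly acidic tertiary hydroxyl is tolerated with a small excess of ylide.

Step 15
Reactants: 25 (Z)-iodoalkene with free C10 hydroxyl
Product: 26 (1S,6R,7R,8R,10S) C10 triethylsilyl ether of 25
Conditions: TESOTf, 2,6-lutidine, CH2Cl2, −40 to 0 °C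
Reagents that add atoms: triethylsilyl trifluoromethanesulfonate, CC[Si](CC)(CC)OS(=O)(=O)C(F)(F)F
Why: Silyl triflate silylation of the hindered tertiary alcohol; a protected O10 cannot form a five-membered lactol with the C3 aldehyde made in the next step.

Step 16
Reactants: 26 fully protected iodoalkene with terminal alkene
Product: 28 (1S,6R,7R,8R,10S) seco aldehyde: lactone with (Z)-2-iodoprop-1-enyl on C6 and on C7 the chain C8H(OAng)–C9H2–C10(CH3)(OTES)–C1H(OTBS)–C2H2–C3HO, via terminal diol 27 (not isolated)
Conditions: OsO4 (2 mol%), NaIO4, 2,6-lutidine, dioxane/H2O (3:1), rt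
Reagents that add atoms: osmium tetroxide, O=[Os](=O)(=O)=O; sodium periodate, [Na+].[O-]I(=O)(=O)=O
Why: Lemieux–Johnson cleavage: electrophilic OsO4 should take the monosubstituted terminal alkene well before the conjugated exocyclic enoate, the angelate or the iodine-bearing trisubstituted alkene, and periodate cleaves the diol to the C3 aldehyde and formaldehyde.

Step 17
Reactants: 28 seco aldehyde with (Z)-alkenyl iodide
Product: 30 (1S,6S,7R,8R,10S)-8-angeloyloxy-1-(tert-butyldimethylsilyloxy)-3-hydroxy-10-(triethylsilyloxy)germacra-4Z,11(13)-dien-6,12-olide (both C3 epimers; 3S drawn), via alkenylchromium dichloride 29 (not isolated)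
Conditions: CrCl2 (15 equiv), NiCl2 (0.15 equiv), DMSO, 2 mM, rt
Reagents that add atoms: none
Why: Nozaki–Hiyama–Kishi reaction: NiCl2 is reduced by CrCl2 to zerovalent nickel, which inserts into the C4–I bond with retention of alkene geometry, and the alkenyl group then passes to trivalent chromium to give 29 while nickel re-enters the cycle. The carbon–chromium bond of 29 adds to the C3 aldehyde, forming C3–C4 and the chromium alkoxide of 30. The closest known reaction type is the Ni/Cr-mediated alkenyl iodide–aldehyde macrocyclisation used for medium and large carbocycles that carry esters and enoates, ten-membered germacrane rings included. The ring closes in the 10-exo-trig mode, favoured over oligomerisation by high dilution and by the cis lactone, which already holds the C5 and C8 arms on one face. The new stereocentre C3 is governed only by the conformation of the closing ring and needs no control, since step 18 converts both epimers into one ketone. The step requires chemoselectivity for the aldehyde, which is secured because alkenyl reagents of trivalent chromium do not add to the lactone, the angelate or the exocyclic enoate and leave silyl ethers alone. The Z geometry is secured by the substrate, since C6 and iodine are cis in 28 and trisubstituted alkenyl–nickel and alkenyl–chromium bonds do not invert.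

Step 18
Reactants: 30 macrocyclic C3 carbinol (epimer mixture)
Product: 31 (1S,6S,7R,8R,10S)-8-angeloyloxy-1-(tert-butyldimethylsilyloxy)-3-oxo-10-(triethylsilyloxy)germacra-4Z,11(13)-dien-6,12-olide
Conditions: Dess–Martin periodinane, NaHCO3, CH2Cl2, 0 °C to rt
Reagents that add atoms: none
Why: Dess–Martin oxidation of the secondary allylic alcohol removes the C3 stereocentre and gives the Z enone without acid or base strong enough to move the alkene or touch the silyl ethers.

Step 19
Reactants: 31 bis-silylated enone
Product: 32 CNP0271189.1, (1S,6S,7R,8R,10S)-8-angeloyloxy-1,10-dihydroxy-3-oxogermacra-4Z,11(13)-dien-6,12-olide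
Conditions: HF·pyridine, pyridine, THF, 0 °C to rt
Reagents that add atoms: none
Why: Fluoride-mediated desilylation of the secondary TBS and tertiary TES ethers; the pyridine buffer keeps the medium mild enough to avoid dehydration of the β-hydroxy ketone and isomerisation of the angelate.

## Compound list

1 | (S)-citramalic acid | OC(=O)C[C@](C)(O)C(=O)O | starting material
2 | dimethyl (S)-citramalate | COC(=O)C[C@](C)(O)C(=O)OC | intermediate
3 | methyl (S)-3,4-dihydroxy-3-methylbutanoate | COC(=O)C[C@](C)(O)CO | intermediate
4 | methyl (S)-3-methyl-3,4-bis(triethylsilyloxy)butanoate | COC(=O)C[C@](C)(O[Si](CC)(CC)CC)CO[Si](CC)(CC)CC | intermediate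
5 | methyl (S)-3-methyl-4-oxo-3-(triethylsilyloxy)butanoate | COC(=O)C[C@](C)(O[Si](CC)(CC)CC)C=O | intermediate
6 | methyl (3S,4S)-4-hydroxy-3-methyl-3-(triethylsilyloxy)hept-6-enoate | C=CC[C@H](O)[C@@](C)(O[Si](CC)(CC)CC)CC(=O)OC | intermediate
7 | methyl (3S,4S)-4-(tert-butyldimethylsilyloxy)-3-methyl-3-(triethylsilyloxy)hept-6-enoate | C=CC[C@H](O[Si](C)(C)C(C)(C)C)[C@@](C)(O[Si](CC)(CC)CC)CC(=O)OC | intermediate
8 | (3S,4S)-4-(tert-butyldimethylsilyloxy)-3-methyl-3-(triethylsilyloxy)hept-6-enal | C=CC[C@H](O[Si](C)(C)C(C)(C)C)[C@@](C)(O[Si](CC)(CC)CC)CC=O | intermediate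
9 | (S)-2,2-dimethyl-1,3-dioxolane-4-carbaldehyde | O=C[C@@H]1COC(C)(C)O1 | starting material
10 | methyl acrylate | C=CC(=O)OC | starting material
11 | methyl 2-{[(4S)-2,2-dimethyl-1,3-dioxolan-4-yl](hydroxy)methyl}prop-2-enoate (carbinol epimers) | COC(=O)C(=C)C(O)[C@@H]1COC(C)(C)O1 | intermediate
12 | methyl (Z)-2-(bromomethyl)-3-[(4R)-2,2-dimethyl-1,3-dioxolan-4-yl]prop-2-enoate | COC(=O)/C(CBr)=C/[C@@H]1COC(C)(C)O1 | intermediate
13 | allylindium dibromide from 12 (trivalent indium, drawn as the monomer) | COC(=O)/C(C[In](Br)Br)=C/[C@@H]1COC(C)(C)O1 | intermediate (not isolated)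
14 | methyl (3R,4R,6S,7S)-7-(tert-butyldimethylsilyloxy)-3-[(4R)-2,2-dimethyl-1,3-dioxolan-4-yl]-4-hydroxy-6-methyl-2-methylidene-6-(triethylsilyloxy)dec-9-enoate | C=CC[C@H](O[Si](C)(C)C(C)(C)C)[C@@](C)(O[Si](CC)(CC)CC)C[C@@H](O)[C@H]([C@@H]1COC(C)(C)O1)C(=C)C(=O)OC | intermediate
15 | angelic acid | C/C=C(/C)C(=O)O | starting material
16 | angelic 2,4,6-trichlorobenzoic anhydride | C/C=C(/C)C(=O)OC(=O)c1c(Cl)cc(Cl)cc1Cl | intermediate (not isolated)
17 | methyl (3R,4R,6S,7S)-4-(angeloyloxy)-7-(tert-butyldimethylsilyloxy)-3-[(4R)-2,2-dimethyl-1,3-dioxolan-4-yl]-6-methyl-2-methylidene-6-(triethylsilyloxy)dec-9-enoate | C=CC[C@H](O[Si](C)(C)C(C)(C)C)[C@@](C)(O[Si](CC)(CC)CC)C[C@@H](OC(=O)/C(C)=C\C)[C@H]([C@@H]1COC(C)(C)O1)C(=C)C(=O)OC | intermediate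
18 | (1S,6R,7S,8R,10S) triol methyl ester: 17 without acetonide and without the C10 silyl group | C=CC[C@H](O[Si](C)(C)C(C)(C)C)[C@@](C)(O)C[C@@H](OC(=O)/C(C)=C\C)[C@H]([C@@H](O)CO)C(=C)C(=O)OC | intermediate (not isolated)
19 | (1S,6R,7R,8R,10S) lactone diol (C5 and C10 hydroxyls free, C1 OTBS, C8 angelate) | C=CC[C@H](O[Si](C)(C)C(C)(C)C)[C@@](C)(O)C[C@@H](OC(=O)/C(C)=C\C)[C@H]1C(=C)C(=O)O[C@H]1CO | intermediate
20 | (1S,6R,7R,8R,10S) lactone C5 aldehyde | C=CC[C@H](O[Si](C)(C)C(C)(C)C)[C@@](C)(O)C[C@@H](OC(=O)/C(C)=C\C)[C@H]1C(=C)C(=O)O[C@H]1C=O | intermediate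
21 | ethyltriphenylphosphonium iodide | CC[P+](c1ccccc1)(c1ccccc1)c1ccccc1.[I-] | starting material
22 | ethylidenetriphenylphosphorane | CC=P(c1ccccc1)(c1ccccc1)c1ccccc1 | intermediate (not isolated)
23 | (1-iodoethyl)triphenylphosphonium iodide | CC(I)[P+](c1ccccc1)(c1ccccc1)c1ccccc1.[I-] | intermediate (not isolated)
24 | (1-iodoethylidene)triphenylphosphorane | CC(I)=P(c1ccccc1)(c1ccccc1)c1ccccc1 | intermediate (not isolated)
25 | (1S,6R,7R,8R,10S) lactone with (Z)-2-iodoprop-1-enyl on C6, C10 hydroxyl free | C=CC[C@H](O[Si](C)(C)C(C)(C)C)[C@@](C)(O)C[C@@H](OC(=O)/C(C)=C\C)[C@H]1C(=C)C(=O)O[C@H]1/C=C(/C)I | intermediate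
26 | (1S,6R,7R,8R,10S) C10 triethylsilyl ether of 25 | C=CC[C@H](O[Si](C)(C)C(C)(C)C)[C@@](C)(O[Si](CC)(CC)CC)C[C@@H](OC(=O)/C(C)=C\C)[C@H]1C(=C)C(=O)O[C@H]1/C=C(/C)I | intermediate
27 | terminal diol from 26 (new carbinol epimers) | OCC(O)C[C@H](O[Si](C)(C)C(C)(C)C)[C@@](C)(O[Si](CC)(CC)CC)C[C@@H](OC(=O)/C(C)=C\C)[C@H]1C(=C)C(=O)O[C@H]1/C=C(/C)I | intermediate (not isolated)
28 | (1S,6R,7R,8R,10S) seco aldehyde with (Z)-alkenyl iodide, precursor of the key step | O=CC[C@H](O[Si](C)(C)C(C)(C)C)[C@@](C)(O[Si](CC)(CC)CC)C[C@@H](OC(=O)/C(C)=C\C)[C@H]1C(=C)C(=O)O[C@H]1/C=C(/C)I | intermediate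
29 | alkenylchromium dichloride from 28 (trivalent chromium) | O=CC[C@H](O[Si](C)(C)C(C)(C)C)[C@@](C)(O[Si](CC)(CC)CC)C[C@@H](OC(=O)/C(C)=C\C)[C@H]1C(=C)C(=O)O[C@H]1/C=C(/C)[Cr](Cl)Cl | intermediate (not isolated)
30 | (1S,6S,7R,8R,10S)-8-angeloyloxy-1-(tert-butyldimethylsilyloxy)-3-hydroxy-10-(triethylsilyloxy)germacra-4Z,11(13)-dien-6,12-olide (3S epimer drawn) | C=C1C(=O)O[C@H]2/C=C(/C)[C@@H](O)C[C@H](O[Si](C)(C)C(C)(C)C)[C@@](C)(O[Si](CC)(CC)CC)C[C@@H](OC(=O)/C(C)=C\C)[C@@H]12 | intermediate
31 | (1S,6S,7R,8R,10S)-8-angeloyloxy-1-(tert-butyldimethylsilyloxy)-3-oxo-10-(triethylsilyloxy)germacra-4Z,11(13)-dien-6,12-olide | C=C1C(=O)O[C@H]2/C=C(/C)C(=O)C[C@H](O[Si](C)(C)C(C)(C)C)[C@@](C)(O[Si](CC)(CC)CC)C[C@@H](OC(=O)/C(C)=C\C)[C@@H]12 | intermediate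
32 | CNP0271189.1, (1S,6S,7R,8R,10S)-8-angeloyloxy-1,10-dihydroxy-3-oxogermacra-4Z,11(13)-dien-6,12-olide | C=C1C(=O)O[C@H]2/C=C(/C)C(=O)C[C@H](O)[C@@](C)(O)C[C@@H](OC(=O)/C(C)=C\C)[C@@H]12 | target

## Step count and least certain steps

Total: 19 steps. The longest linear sequence is 17 steps (steps 1–7 and 10–19, from 1); steps 8 and 9 form a two-step branch from 9 and 10.

**Step 17 (key step).** The most likely failure is a slow ring closure. The ten-membered transition state is strained and two silyl ethers flank the aldehyde, so reductive loss of iodine from the alkenyl metal and intermolecular addition could outrun cyclisation. The fallback sets out from 25 and comes back at 32. It changes the constraint on the closing chain and the protecting-group end game. HF·pyridine removes the C1 silyl ether of 25 to give the 1,10-diol F1. 2-Methoxypropene and PPTS tie O1 and O10 into the acetonide F2, which replaces the two bulky silyl groups next to the reacting aldehyde by one small ring. The Lemieux–Johnson cleavage used in step 16 gives the seco aldehyde F3. CrCl2 with catalytic NiCl2 under the same dilution closes the ring to the carbinol F4, and Dess–Martin oxidation gives the enone acetonide F5. Aqueous acetic acid then frees the diol and returns the route at 32.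

**Step 10.** Three processes could fail:

- wrong facial selection at C7, if the aldehyde approaches anti to the dioxolane C–O bond through an open transition state instead of being delivered on the oxygen-bearing face;
- erosion of syn selectivity in the aqueous medium;
- 1,4-elimination of the allylindium toward a dienoate.

The fallback sets out from 11 and comes back at 14. It replaces the indium Barbier reaction by an allylboration through a tight boron chair in an anhydrous medium. Acetylation of 11 (Ac2O, pyridine) gives the allylic acetate F6. B2pin2 with Pd2(dba)3 (zerovalent palladium) substitutes the acetate with allyl shift to give the allylboronate F7, with C6 cis to the boron-bearing carbon. Heating F7 with 8 in toluene, followed by aqueous NaHCO3, gives 14. Allylboronates do not eliminate, and their closed six-membered transition state transmits the alkene geometry faithfully.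

**Step 14.** Three processes could fail:

- epimerisation at C6 by enolisation of the α-acyloxy aldehyde under the basic ylide;
- conjugate addition of the ylide to the exocyclic enoate;
- leakage to the E iodide.

The fallback sets out from 20 and comes back at 30. It builds the haloalkene without a basic ylide. Ramirez olefination (CBr4, PPh3, 2,6-lutidine) converts 20 into the 1,1-dibromoalkene F8. A trans-selective Negishi monomethylation (MeZnCl, Pd(PPh3)4, zerovalent palladium) replaces the bromine anti to C6 and gives the (Z)-2-bromoalkene F9. Silylation as in step 15 gives the triethylsilyl ether F10, and the cleavage of step 16 gives the bromo seco aldehyde F11. The CrCl2/NiCl2 closure of step 17, which also accepts alkenyl bromides, then gives 30.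

**Step 16.** The likely failure is over-oxidation. The exocyclic methylene of the lactone is the least hindered of the electron-poor alkenes and could be osmylated alongside the terminal alkene. The fallback sets out from 26 and comes back at 31. It masks that alkene during the oxidative and metal-mediated steps. Dimethylamine adds to the methylene lactone of 26 to give the β-aminomethyl lactone F12. Dihydroxylation and periodate cleavage of the only remaining unhindered alkene give the aldehyde F13. The CrCl2/NiCl2 closure gives the carbinol F14, and Dess–Martin oxidation gives the amino enone F15. Methyl iodide quaternises the amine to the methiodide F16, and NaHCO3 induces elimination of trimethylamine, which restores the exocyclic alkene and returns the route at 31.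

## Further compounds

F1 | step 17 | 1,10-diol from 25 (C1 silyl ether removed) | C=CC[C@H](O)[C@@](C)(O)C[C@@H](OC(=O)/C(C)=C\C)[C@H]1C(=C)C(=O)O[C@H]1/C=C(/C)I
F2 | step 17 | O1,O10-acetonide of F1 | C=CC[C@@H]1OC(C)(C)O[C@@]1(C)C[C@@H](OC(=O)/C(C)=C\C)[C@H]1C(=C)C(=O)O[C@H]1/C=C(/C)I
F3 | step 17 | acetonide seco aldehyde | O=CC[C@@H]1OC(C)(C)O[C@@]1(C)C[C@@H](OC(=O)/C(C)=C\C)[C@H]1C(=C)C(=O)O[C@H]1/C=C(/C)I
F4 | step 17 | acetonide macrocyclic C3 carbinol (3S epimer drawn) | C=C1C(=O)O[C@H]2/C=C(/C)[C@@H](O)C[C@@H]3OC(C)(C)O[C@@]3(C)C[C@@H](OC(=O)/C(C)=C\C)[C@@H]12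
F5 | step 17 | acetonide macrocyclic enone | C=C1C(=O)O[C@H]2/C=C(/C)C(=O)C[C@@H]3OC(C)(C)O[C@@]3(C)C[C@@H](OC(=O)/C(C)=C\C)[C@@H]12
F6 | step 10 | methyl 2-{acetoxy[(4S)-2,2-dimethyl-1,3-dioxolan-4-yl]methyl}prop-2-enoate | COC(=O)C(=C)C(OC(C)=O)[C@@H]1COC(C)(C)O1
F7 | step 10 | methyl (E)-3-[(4R)-2,2-dimethyl-1,3-dioxolan-4-yl]-2-[(4,4,5,5-tetramethyl-1,3,2-dioxaborolan-2-yl)methyl]prop-2-enoate | COC(=O)/C(CB1OC(C)(C)C(C)(C)O1)=C/[C@@H]2COC(C)(C)O2
F8 | step 14 | 1,1-dibromoalkene from 20 | C=CC[C@H](O[Si](C)(C)C(C)(C)C)[C@@](C)(O)C[C@@H](OC(=O)/C(C)=C\C)[C@H]1C(=C)C(=O)O[C@H]1C=C(Br)Br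
F9 | step 14 | (Z)-2-bromoprop-1-enyl lactone, C10 hydroxyl free | C=CC[C@H](O[Si](C)(C)C(C)(C)C)[C@@](C)(O)C[C@@H](OC(=O)/C(C)=C\C)[C@H]1C(=C)C(=O)O[C@H]1/C=C(/C)Br
F10 | step 14 | C10 triethylsilyl ether of F9 | C=CC[C@H](O[Si](C)(C)C(C)(C)C)[C@@](C)(O[Si](CC)(CC)CC)C[C@@H](OC(=O)/C(C)=C\C)[C@H]1C(=C)C(=O)O[C@H]1/C=C(/C)Br
F11 | step 14 | bromo seco aldehyde | O=CC[C@H](O[Si](C)(C)C(C)(C)C)[C@@](C)(O[Si](CC)(CC)CC)C[C@@H](OC(=O)/C(C)=C\C)[C@H]1C(=C)C(=O)O[C@H]1/C=C(/C)Br
F12 | step 16 | dimethylamine adduct of 26 at C13 (C11 epimers) | C=CC[C@H](O[Si](C)(C)C(C)(C)C)[C@@](C)(O[Si](CC)(CC)CC)C[C@@H](OC(=O)/C(C)=C\C)[C@H]1C(CN(C)C)C(=O)O[C@H]1/C=C(/C)I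
F13 | step 16 | amino seco aldehyde | O=CC[C@H](O[Si](C)(C)C(C)(C)C)[C@@](C)(O[Si](CC)(CC)CC)C[C@@H](OC(=O)/C(C)=C\C)[C@H]1C(CN(C)C)C(=O)O[C@H]1/C=C(/C)I
F14 | step 16 | amino macrocyclic C3 carbinol (3S epimer drawn) | CN(C)CC1C(=O)O[C@H]2/C=C(/C)[C@@H](O)C[C@H](O[Si](C)(C)C(C)(C)C)[C@@](C)(O[Si](CC)(CC)CC)C[C@@H](OC(=O)/C(C)=C\C)[C@@H]12
F15 | step 16 | amino macrocyclic enone | CN(C)CC1C(=O)O[C@H]2/C=C(/C)C(=O)C[C@H](O[Si](C)(C)C(C)(C)C)[C@@](C)(O[Si](CC)(CC)CC)C[C@@H](OC(=O)/C(C)=C\C)[C@@H]12
F16 | step 16 | trimethylammonium iodide of F15 | C[N+](C)(C)CC1C(=O)O[C@H]2/C=C(/C)C(=O)C[C@H](O[Si](C)(C)C(C)(C)C)[C@@](C)(O[Si](CC)(CC)CC)C[C@@H](OC(=O)/C(C)=C\C)[C@@H]12.[I-]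
A1 | alternative 1 | open-chain C3 aldoxime with terminal C1=C2 alkene | C=C[C@@](C)(O)C[C@@H](O[Si](C)(C)C(C)(C)C)[C@H]1CC(=O)O[C@H]1/C=C(/C)C=NO
A2 | alternative 1 | isoxazoline-bridged cyclodecene lactone | C1C2=NO[C@@H]1[C@@](C)(O)C[C@@H](O[Si](C)(C)C(C)(C)C)[C@H]3CC(=O)O[C@H]3/C=C2/C
A3 | alternative 2 | trans-1,2-dialkenylcyclohexenol (enol ether arm on the carbinol carbon, isopropenyl on the neighbour) | O[C@]1(/C=C/OCc2ccc(OC)cc2)C=C(C)[C@H](O[Si](C)(C)C(C)(C)C)C[C@@H]1C(C)=C
A4 | alternative 2 | ten-membered (4Z,1(10)E)-dienone with C8 PMB ether | C1[C@H](OCc2ccc(OC)cc2)C/C(C)=C/C[C@@H](O[Si](C)(C)C(C)(C)C)/C(C)=C\C1=O
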